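The impurity in the flask, 3.3 mM, is less than the catalyst charged, 4.00 mM, so I write the balance of the impurity first.

| setting | oak | maple | ash | flask |
|---|---|---|---|---|
| left-handed substrate | 0.20 M | 0.20 M | 0.20 M | 0.20 M |
| right-handed substrate | 0.20 M | 0.20 M | 0.20 M | 0.20 M |
| coupling partner | 1.2 equiv | 1.2 equiv | 1.8 equiv | 1.20 equiv |
| free catalyst | 2.8 mol% | 4.4 mol% | 2 mol% | 2 mol% |
| impurity | 3.3 mM | 3.3 mM | 3.3 mM | 3.3 mM |
| remark | run made earlier | run made earlier | run made earlier |  |

| run | time / min | left-handed product / % | left-handed substrate / % |
|---|---|---|---|
| oak | 5.00 | 27 | 23 |
| oak | 12.0 | 35 | 23 |
| oak | 25.0 | 38 | 19 |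
| oak | 40.0 | 37 | 20 |
| maple | 3.00 | 29 | 19 |
| maple | 6.00 | 35 | 17 |
| maple | 15.0 | 34 | 19 |
| maple | 40.0 | 38 | 20 |
| ash | 10.0 | 35 | 19 |
| ash | 20.0 | 47 | 16 |
| ash | 25.0 | 44 | 14 |
| ash | 40.0 | 49 | 9 |

(readings scatter by 1.5 percentage points)

- apparent order in coupling partner when 20% of the left-handed substrate and right-handed substrate together are converted (percent change of the rate of making left-handed product for one percent more coupling partner charged)
- apparent order in free catalyst when 20% of the left-handed substrate and right-handed substrate together are converted (percent change of the rate of making left-handed product for one percent more free catalyst charged)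

- free catalyst is single-handed; left-handed substrate and right-handed substrate are mirror images of each other, charged as a racemate, each of them at the stated concentration

1. Going from oak to maple raises the catalyst charge by a factor of 1.57. Left-handed product reads 35% after 12.0 min in oak and 35% after 6.00 min in maple, a factor of 2.00 in time as read, more than the factor in catalyst. So I take the impurity to remove free catalyst one for one.

2. In the flask the surviving catalyst is 0.700 mM, the catalyst charge minus the impurity charge. The impurity is the limiting reagent of that loss.

3. First instants: free catalyst equals the charge. The coupling steps run while the impurity starts to bite, and I expect the order in free catalyst to begin near one.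

4. Middle: catalyst and impurity fall together. I place the 20% mark here. With the same charges of catalyst and impurity, a flask that reaches the mark sooner should meet more free catalyst, so I expect more coupling partner to help in two ways: by its own concentration and by the earlier arrival.

5. End: I expect the impurity to fall towards zero and free catalyst to fall towards the surviving catalyst, 0.700 mM. One percent more catalyst charged then gives 5.71 percent more surviving catalyst, and that is the highest order I reckon with. Coupling partner lasts until 60.0% of both substrates has reacted.

6. I commit to an order in free catalyst between one and 5.71. The forecast gives 1.5 for coupling partner and 1.6 for free catalyst, holding that “the impurity is likely titrating catalyst”.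

7. The flask gives 2.3 for coupling partner and 2.3 for free catalyst, at the mark reached after 1.32 min. Both are higher than the forecast, and the second is lower than the highest order I reckoned with.

    coupling partner + free catalyst + left-handed substrate → free catalyst + left-handed product (k = 480 M⁻² min⁻¹)
    coupling partner + free catalyst + right-handed substrate → free catalyst + right-handed product (k = 220 M⁻² min⁻¹)
    left-handed substrate ⇌ right-handed substrate (k = 0.0660 min⁻¹)
    free catalyst + impurity → spent catalyst (k = 350 M⁻¹ min⁻¹)

In this flask both coupling steps ran while the impurity took catalyst: after 3.00 min the impurity stood at 13.9% of its charge and free catalyst at 29.0%. From 15.0 min free catalyst held at 17.9%, which is 0.716 mM against a surviving catalyst of 0.700 mM, and coupling partner fell to 0% by 300 min. On the maple run the same subtraction leaves 5.50 mM, which is 2.39 times oak's, and its left-handed product reads 35% after 6.00 min.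

(Readings and results were generated by integration from invented constants, and the scatter is random.)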